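**Assumption:** 2-bromo-5-(hydroxymethyl)phenol, 2-bromoallyl alcohol, angelic acid and (R)-2-methylbutanoic acid are taken as catalogue compounds. The SMILES decodes to an (R)-oxirane carbon, two (R)-2-methylbutanoates and a (Z)-enoate (angelate).

## Retrosynthetic overview

- The oxirane is the only ring and is formed last, by C–O bond formation: catalyst-controlled epoxidation of the 1,1-disubstituted styrenyl alkene of a triester precursor.
- The triester comes from three acyl C–O bonds on one triol: phenol + angelic acid first, then both primary alcohols + (R)-2-methylbutanoic acid in one operation.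
- The triol comes from one aryl–vinyl C–C bond: one-pot borylation/Suzuki coupling of the bromophenol with 2-bromoallyl alcohol.
- Stereocentres: both 2-methylbutanoyl centres are bought; the oxirane carbon is set in the last step.

## Route

**Step 1**
Reactants: 1 2-bromo-5-(hydroxymethyl)phenol; 2 2-bromoprop-2-en-1-ol
Product: 4 2-[2-hydroxy-4-(hydroxymethyl)phenyl]prop-2-en-1-ol, via aryl pinacol boronate 3 (not isolated)
Conditions: B2pin2 (1.1 equiv), XPhos Pd G2 (2 mol %), KOAc (3 equiv), dioxane, 90 °C; then 2 (1.3 equiv), 3 M aq K3PO4 (3 equiv), 70 °C, same pot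
Reagents that add atoms: none
Why: Miyaura borylation followed by Suzuki–Miyaura coupling in one pot; the C–Br bond of 1 fixes the regiochemistry (vinyl ortho to OH, para to CH2OH), free OH groups are tolerated, and the free allylic alcohol is not ionised by Pd(0).

**Step 2**
Reactants: 4 2-[2-hydroxy-4-(hydroxymethyl)phenyl]prop-2-en-1-ol; 5 angelic acid
Product: 7 5-(hydroxymethyl)-2-(3-hydroxyprop-1-en-2-yl)phenyl (2Z)-2-methylbut-2-enoate, via angeloyl chloride 6 (not isolated)
Conditions: 5 (1.1 equiv), 1-chloro-N,N,2-trimethylprop-1-en-1-amine (1.15 equiv), CH2Cl2, 0 °C; then 4, K2CO3 (1.5 equiv), acetone, 0 °C; use crude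
Reagents that add atoms: none
Why: Acid chloride formation under neutral, HCl-free conditions keeps the Z geometry, and carbonate ionises only the phenol (pKa about 10 against about 16), so Schotten–Baumann-type O-acylation is selective for the phenoxide.

**Step 3**
Reactants: 7 5-(hydroxymethyl)-2-(3-hydroxyprop-1-en-2-yl)phenyl (2Z)-2-methylbut-2-enoate; 8 (R)-2-methylbutanoic acid
Product: 9 2-[4-({[(2R)-2-methylbutanoyl]oxy}methyl)-2-{[(2Z)-2-methylbut-2-enoyl]oxy}phenyl]prop-2-en-1-yl (2R)-2-methylbutanoate
Conditions: 8 (2.5 equiv), DIC (2.6 equiv), DMAP (0.2 equiv), CH2Cl2, 0 °C to rt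
Reagents that add atoms: none
Why: Steglich esterification of both primary alcohols at once; no ketene or strong base is involved, so the α-centre of the simple α-alkyl acid is retained, and the hindered aryl angelate is left alone.

**Step 4**
Reactants: 9 2-[4-({[(2R)-2-methylbutanoyl]oxy}methyl)-2-{[(2Z)-2-methylbut-2-enoyl]oxy}phenyl]prop-2-en-1-yl (2R)-2-methylbutanoate
Product: 10 {(2R)-2-[4-({[(2R)-2-methylbutanoyl]oxy}methyl)-2-{[(2Z)-2-methylbut-2-enoyl]oxy}phenyl]oxiran-2-yl}methyl (2R)-2-methylbutanoate
Conditions: [Fe(OTf)2(Me2N-PDP)] (3 mol %), N-(1,8-naphthaloyl)isoleucine (4 mol %), 30% aq H2O2 (1.5 equiv, syringe pump), MeCN, −30 °C; use the catalyst/co-ligand antipode that gives Si-face delivery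
Reagents that add atoms: hydrogen peroxide, OO
Why: Proposed new method: catalyst-controlled asymmetric epoxidation of a 2-arylallyl carboxylate with a chiral non-heme iron aminopyridine complex, H2O2 and an amino-acid co-ligand; the iron-bound carboxylic acid assists O–O heterolysis to an electrophilic Fe(V)(O)(O2CR) oxidant that transfers O to the more electron-rich styrenyl C=C (the conjugated, electron-poor angelate reacts much more slowly), and the ligand wall plus chiral carboxylate distinguish the twisted ortho-acyloxyaryl group (large) from CH2OC(O)R (medium) so that O enters on the Si face of the alkene carbon (CH2O > aryl > =CH2) and gives the (R)-oxirane; the two faces give diastereomers because of the two remote (R) centres, so selectivity is read as d.r. and the minor epimer can be removed by HPLC; closest known reaction type: iron-aminopyridine/H2O2 asymmetric epoxidation of α-alkylstyrenes, not shown on allylic esters of this kind.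

## Compound list

1 | 2-bromo-5-(hydroxymethyl)phenol | OCc1ccc(Br)c(O)c1 | starting material
2 | 2-bromoprop-2-en-1-ol (2-bromoallyl alcohol) | OCC(Br)=C | starting material
3 | 5-(hydroxymethyl)-2-(4,4,5,5-tetramethyl-1,3,2-dioxaborolan-2-yl)phenol | OCc1ccc(B2OC(C)(C)C(C)(C)O2)c(O)c1 | intermediate
4 | 2-[2-hydroxy-4-(hydroxymethyl)phenyl]prop-2-en-1-ol | OCC(=C)c1ccc(CO)cc1O | intermediate
5 | angelic acid, (2Z)-2-methylbut-2-enoic acid | C/C=C(/C)C(=O)O | starting material
6 | angeloyl chloride, (2Z)-2-methylbut-2-enoyl chloride | C/C=C(/C)C(=O)Cl | intermediate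
7 | 5-(hydroxymethyl)-2-(3-hydroxyprop-1-en-2-yl)phenyl (2Z)-2-methylbut-2-enoate | C/C=C(/C)C(=O)Oc1cc(CO)ccc1C(=C)CO | intermediate
8 | (R)-2-methylbutanoic acid | CC[C@@H](C)C(=O)O | starting material
9 | 2-[4-({[(2R)-2-methylbutanoyl]oxy}methyl)-2-{[(2Z)-2-methylbut-2-enoyl]oxy}phenyl]prop-2-en-1-yl (2R)-2-methylbutanoate | C/C=C(/C)C(=O)Oc1cc(COC(=O)[C@H](C)CC)ccc1C(=C)COC(=O)[C@H](C)CC | intermediate
10 | {(2R)-2-[4-({[(2R)-2-methylbutanoyl]oxy}methyl)-2-{[(2Z)-2-methylbut-2-enoyl]oxy}phenyl]oxiran-2-yl}methyl (2R)-2-methylbutanoate | C/C=C(/C)C(=O)Oc1cc(COC(=O)[C@H](C)CC)ccc1[C@]1(COC(=O)[C@H](C)CC)CO1 | target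

## Step count and risks

Total steps: 4. Longest linear sequence: 4 (1 → 4 → 7 → 9 → 10).

**Step 4 (proposed new epoxidation).** The risks are insufficient facial selectivity, competing oxidation of the angelate, or Lewis-acid opening of the tertiary benzylic oxirane. The fallback uses known chemistry, sets out from 7 and comes back at 10. Sharpless asymmetric epoxidation of the free allylic alcohol of 7 (Ti(OiPr)4, L-(+)-DIPT, TBHP, 4 Å MS, CH2Cl2, −20 °C) gives 5-(hydroxymethyl)-2-[(2S)-2-(hydroxymethyl)oxiran-2-yl]phenyl (2Z)-2-methylbut-2-enoate F3. L-(+)-tartrate gives the (S)-epoxy alcohol by the usual Sharpless sense. Double Steglich esterification of F3 with 8 (DIC, DMAP, CH2Cl2, 0 °C) then gives 10. The descriptor changes from S to R on acylation only because CH2OC(O)R outranks the ring CH2; the spatial arrangement is unchanged. The same material serves as the authentic sample for assigning the d.r. of step 4.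

**Step 1 (one-pot borylation/Suzuki on the unprotected bromophenol).** The ortho-hydroxyaryl boronate 3 may protodeboronate. The fallback reverses the polarity, sets out from 1 and comes back at 4. Molybdenum-catalysed α-selective hydrostannation of propargyl alcohol with Bu3SnH gives 2-(tributylstannyl)prop-2-en-1-ol F1. Stille coupling of F1 with 1 (Pd(PPh3)4, CuI, DMF, 80 °C) gives 4 without an aryl boron intermediate.

**Step 2 (phenol-selective angeloylation).** The risks are acylation of the primary alcohols, phenol-to-allylic-OH acyl migration in 7, and Z-to-E drift. The fallback reverses the order of acylation, sets out from 4 and comes back at 9. Lipase (immobilised CAL-B) esterification of the two primary alcohols of 4 with 8 (toluene, 4 Å MS, 45 °C) leaves the phenol free and gives 2-[2-hydroxy-4-({[(2R)-2-methylbutanoyl]oxy}methyl)phenyl]prop-2-en-1-yl (2R)-2-methylbutanoate F2. Acylation of the single remaining OH of F2 with 6 (K2CO3, acetone, 0 °C) gives 9, with no aliphatic OH left to compete or accept a migrating acyl group.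

## Further compounds

F1 | step 1 | 2-(tributylstannyl)prop-2-en-1-ol | C=C(CO)[Sn](CCCC)(CCCC)CCCC
F2 | step 2 | 2-[2-hydroxy-4-({[(2R)-2-methylbutanoyl]oxy}methyl)phenyl]prop-2-en-1-yl (2R)-2-methylbutanoate | CC[C@@H](C)C(=O)OCC(=C)c1ccc(COC(=O)[C@H](C)CC)cc1O
F3 | step 4 | 5-(hydroxymethyl)-2-[(2S)-2-(hydroxymethyl)oxiran-2-yl]phenyl (2Z)-2-methylbut-2-enoate | C/C=C(/C)C(=O)Oc1cc(CO)ccc1[C@]1(CO)CO1
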